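**Assumption:** ring carbons are numbered C1' (chain-bearing) to C6' and the chain C1 (benzylic) to C20. The target has no stereocenter, so nothing has to be set or preserved.

## Retrosynthetic overview

- The target, 1-(3,4-dihydroxyphenyl)icosan-5-one, has one ring, a benzene ring that is bought intact; no ring is formed in the route. The strategy rests on the catechol: the two oxygens on C3' and C4' of the benzene ring, with the C4' oxygen para to the chain carbon C1'. Removing the C3' oxygen leaves a para-alkylphenol whose two ortho carbons (C3' and C5') are equivalent, so the C3'–O bond can be made last and no protecting group is needed.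
- C3'–O: ortho-oxygenation of 1-(4-hydroxyphenyl)icosan-5-one with 2-iodoxybenzoic acid (IBX) to the ortho-quinone, which is reduced in the same flask with Na2S2O4.
- C5–C6: Weinreb amide of 5-(4-hydroxyphenyl)pentanoic acid plus pentadecylmagnesium bromide (from 1-bromopentadecane), with the phenol left free.

Key step: step 4

## Route

Step 1
Reactants: 1 5-(4-hydroxyphenyl)pentanoic acid
Product: 2 5-(4-hydroxyphenyl)-N-methoxy-N-methylpentanamide
Conditions: MeNH(OMe)·HCl (1.3 equiv), EDC·HCl (1.3 equiv), HOBt, N-methylmorpholine (3 equiv), CH2Cl2/DMF, 0 °C to rt
Reagents that add atoms: N,O-dimethylhydroxylamine hydrochloride, CNOC.Cl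
Why: Carbodiimide/HOBt amide coupling (Weinreb amide formation); the amine nitrogen is far more nucleophilic towards the HOBt active ester than the neutral phenol under these weakly basic conditions, so the amide should form without phenol protection.

Step 2
Reactants: 3 1-bromopentadecane
Product: 4 pentadecylmagnesium bromide (THF solution, titrated and used directly)
Conditions: Mg turnings, cat. I2, THF, slow addition, 40–50 °C
Reagents that add atoms: magnesium, [Mg]
Why: Grignard reagent formation by insertion of magnesium into a primary C–Br bond; slow addition of the bromide keeps Wurtz coupling of the long chain low.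

Step 3
Reactants: 2 5-(4-hydroxyphenyl)-N-methoxy-N-methylpentanamide; 4 pentadecylmagnesium bromide (3 equiv)
Product: 6 1-(4-hydroxyphenyl)icosan-5-one, via chelated tetrahedral bromomagnesium adduct 5 (not isolated)
Conditions: THF, 0 °C to rt; then 1 M HCl, 0 °C
Reagents that add atoms: none
Why: Weinreb ketone synthesis: the first equivalent of 4 converts the phenol into an inert bromomagnesium phenoxide (ArOMgBr), the second adds to the amide carbonyl to give the five-membered N-methoxy chelate 5, which resists further addition and collapses to the ketone only on the acidic quench.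

Step 4
Reactants: 6 1-(4-hydroxyphenyl)icosan-5-one
Product: 8 1-(3,4-dihydroxyphenyl)icosan-5-one, via ortho-quinone 4-(5-oxoicosyl)cyclohexa-3,5-diene-1,2-dione 7 (not isolated)
Conditions: IBX (1.2 equiv), CHCl3/MeOH 3:1, −20 °C to 0 °C, dark; then aq. Na2S2O4 (excess), same flask, 0 °C to rt
Reagents that add atoms: 2-iodoxybenzoic acid (IBX), O=C1OI(=O)(O)c2ccccc12
Why: The phenol oxygen of 6 exchanges with the hydroxyl ligand on the pentavalent iodine of IBX; within this aryloxy iodine complex the iodine-bound oxygen shifts to the ortho carbon C3', forming the C3'–O bond while iodine falls to the trivalent state, and after tautomerization a second two-electron oxidation expels 2-iodobenzoic acid (monovalent iodine) and releases ortho-quinone 7. The closest known reaction type is the IBX ortho-oxygenation of phenols to ortho-quinones with reductive work-up to catechols, the chemical counterpart of tyrosinase acting on para-alkylphenols. No ring is closed and no stereocenter is formed. Ortho selectivity follows from intramolecular oxygen delivery and from the chain blocking the para carbon C1', and C3' and C5' are equivalent, so only one regioisomer can form. Chemoselectivity rests on the low temperature, at which the saturated C5 ketone, its alpha hydrogens and the benzylic C1 hydrogens are not attacked by IBX. Na2S2O4 is added as soon as 6 is consumed, so that 7 is reduced to catechol 8 before it can tautomerize through its benzylic C1 hydrogens to a quinone methide.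

## Compound list

1 | 5-(4-hydroxyphenyl)pentanoic acid | O=C(O)CCCCc1ccc(O)cc1 | starting material
2 | 5-(4-hydroxyphenyl)-N-methoxy-N-methylpentanamide | CON(C)C(=O)CCCCc1ccc(O)cc1 | intermediate
3 | 1-bromopentadecane | CCCCCCCCCCCCCCCBr | starting material
4 | pentadecylmagnesium bromide | CCCCCCCCCCCCCCC[Mg]Br | intermediate
5 | bromomagnesium 1-[4-(bromomagnesiooxy)phenyl]-5-[methoxy(methyl)amino]icosan-5-olate (chelated tetrahedral adduct) | CCCCCCCCCCCCCCCC(O[Mg]Br)(CCCCc1ccc(O[Mg]Br)cc1)N(C)OC | intermediate
6 | 1-(4-hydroxyphenyl)icosan-5-one | CCCCCCCCCCCCCCCC(=O)CCCCc1ccc(O)cc1 | intermediate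
7 | 4-(5-oxoicosyl)cyclohexa-3,5-diene-1,2-dione | CCCCCCCCCCCCCCCC(=O)CCCCC1=CC(=O)C(=O)C=C1 | intermediate
8 | 1-(3,4-dihydroxyphenyl)icosan-5-one | CCCCCCCCCCCCCCCC(=O)CCCCc1ccc(O)c(O)c1 | target

## Step count and risks

Total step count: 4 (steps 1 to 4, including the preparation of the Grignard reagent).
Longest linear sequence: 3 steps (1 → 2 → 6 → 8; equally 3 → 4 → 6 → 8).

Steps most likely to fail:

1. **Step 4 (key step).** The 4-alkyl ortho-quinone may decay before it is reduced: tautomerization through the benzylic C1 hydrogens to a quinone methide, then addition of methanol or oligomerization. Oxygen transfer may also stall on the poorly soluble long-chain phenol. The fallback sets out from 6 and installs the C3' oxygen through a carbon substituent instead. Ortho-formylation of 6 (MgCl2, Et3N, paraformaldehyde, THF, reflux) should give 2-hydroxy-5-(5-oxoicosyl)benzaldehyde F1, again as a single regioisomer because both ortho carbons are equivalent. Dakin oxidation of F1 (H2O2, aq. NaOH/THF, 0 °C to rt, under N2) should proceed through 2-hydroxy-5-(5-oxoicosyl)phenyl formate F2, which is hydrolysed in the same flask; acidification returns the route at 8. The saturated ketone should not undergo Baeyer–Villiger oxidation under alkaline H2O2.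

2. **Step 3.** The bromomagnesium phenoxide of 2 may aggregate or precipitate and stall the addition, and Wurtz homocoupling may lower the titre of 4, leaving the amide unconsumed. The fallback sets out from 2 and masks the phenol. Silylation (TBSCl, imidazole, DMF, rt) should give 5-[4-(tert-butyldimethylsilyloxy)phenyl]-N-methoxy-N-methylpentanamide F3. Addition of 4 (1.3 equiv, THF, 0 °C; aq. NH4Cl) should give 1-[4-(tert-butyldimethylsilyloxy)phenyl]icosan-5-one F4. Desilylation (TBAF, AcOH, THF, 0 °C) returns the route at 6.

3. **Step 1.** The activated acid may acylate the phenol oxygen of a second molecule, giving oligomeric aryl esters in competition with amide formation. The fallback sets out from 1 and avoids any activated acyl species. Fischer esterification (MeOH, cat. H2SO4, reflux) should give methyl 5-(4-hydroxyphenyl)pentanoate F5. Aminolysis of F5 with the chloromagnesium amide of N,O-dimethylhydroxylamine (MeNH(OMe)·HCl, iPrMgCl in excess, THF, −20 °C to 0 °C) returns the route at 2; the phenol is carried through as its magnesium phenoxide.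

## Further compounds

F1 | step 4 | 2-hydroxy-5-(5-oxoicosyl)benzaldehyde | CCCCCCCCCCCCCCCC(=O)CCCCc1ccc(O)c(C=O)c1
F2 | step 4 | 2-hydroxy-5-(5-oxoicosyl)phenyl formate | CCCCCCCCCCCCCCCC(=O)CCCCc1ccc(O)c(OC=O)c1
F3 | step 3 | 5-[4-(tert-butyldimethylsilyloxy)phenyl]-N-methoxy-N-methylpentanamide | CON(C)C(=O)CCCCc1ccc(O[Si](C)(C)C(C)(C)C)cc1
F4 | step 3 | 1-[4-(tert-butyldimethylsilyloxy)phenyl]icosan-5-one | CCCCCCCCCCCCCCCC(=O)CCCCc1ccc(O[Si](C)(C)C(C)(C)C)cc1
F5 | step 1 | methyl 5-(4-hydroxyphenyl)pentanoate | COC(=O)CCCCc1ccc(O)cc1
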